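**Plan**
- Retrosynthesis: the seven phenols are masked as benzyl ethers. Ring C of the flavanone is then opened at C3–C4 together with C2–H, giving a ring-A aldehyde (C4–H) and a 1-arylvinyl ether O1–C2(=C3H2). Next the vinyl C2–O1 bond is cut (phenol plus 1-bromovinyl arene), and last the biaryl bond C5'(ring B)–C6 of the flavone unit.
- Enabling feature: in ring C the carbonyl carbon C4 sits on ring A ortho to O1, C3 is an unsubstituted CH2, and C2 carries H, O1 and ring B. This is the pattern left when a formyl C–H adds across the terminal alkene of an O1-bound 1-arylvinyl group.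
- Forward order: apigenin (the complete flavone unit) is benzylated and iodinated at C6. Ring B enters as an acetophenone boronate and a Suzuki–Miyaura coupling makes the biaryl. The acetyl group becomes a 1-bromovinyl group, which is O-vinylated by the ring-A salicylaldehyde. Ring C is closed in the penultimate step, and hydrogenolysis finishes the route.
- Stereochemistry: the only stereocentre, C2 (S), is created in the ring closure by a chiral diphosphine on rhodium. That step is neutral and only a neutral hydrogenolysis follows, so the base-labile C2–O1 bond never meets base.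

Key step: step 12

Remark: the biaryl axis (three ortho substituents, no axial configuration in the target SMILES) is taken as freely rotating; atropisomers are not considered.
Remark: which antipode of the diphosphine leads to (2S) cannot be assigned with certainty in advance; a calibration run with DTBM-SEGPHOS on a model 2-[(1-phenylvinyl)oxy]benzaldehyde would settle the choice.

**Route**

Step 1
Reactants: 1 apigenin
Product: 2 7,4'-di-O-benzylapigenin (7-benzyloxy-2-(4-benzyloxyphenyl)-5-hydroxy-4H-chromen-4-one)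
Conditions: BnBr (2.2 equiv), K2CO3, DMF, rt to 50 °C
Reagents that add atoms: benzyl bromide, BrCc1ccccc1
Why: Williamson ether synthesis; the 5-OH is hydrogen-bonded to the C4 carbonyl and is the least nucleophilic, so alkylation should stop at the 7- and 4'-oxygens.

Step 2
Reactants: 2 7,4'-di-O-benzylapigenin
Product: 3 6-iodo-7,4'-di-O-benzylapigenin (7-benzyloxy-2-(4-benzyloxyphenyl)-5-hydroxy-6-iodo-4H-chromen-4-one)
Conditions: benzyltrimethylammonium dichloroiodate (1.1 equiv), CaCO3, CH2Cl2/MeOH, rt
Reagents that add atoms: benzyltrimethylammonium dichloroiodate, C[N+](C)(C)Cc1ccccc1.Cl[I-]Cl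
Why: Electrophilic aromatic iodination; with the 5-OH free this reagent is known to attack 5-hydroxy-7-alkoxyflavones at C6, ortho to the free phenol, and not at C8.

Step 3
Reactants: 3 6-iodo-7,4'-di-O-benzylapigenin
Product: 4 6-iodo-5,7,4'-tri-O-benzylapigenin (5,7-bis(benzyloxy)-2-(4-benzyloxyphenyl)-6-iodo-4H-chromen-4-one)
Conditions: BnBr (1.5 equiv), Cs2CO3, n-Bu4NI (cat.), DMF, 60 °C
Reagents that add atoms: benzyl bromide, BrCc1ccccc1
Why: Williamson ether synthesis under forcing conditions, needed because the remaining phenol is chelated and flanked by iodine; the flavone has no other acidic site.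

Step 4
Reactants: 5 acetovanillone (1-(4-hydroxy-3-methoxyphenyl)ethanone)
Product: 6 1-(3-bromo-4-hydroxy-5-methoxyphenyl)ethanone
Conditions: Br2 (1.05 equiv), AcOH, rt
Reagents that add atoms: bromine, BrBr
Why: Electrophilic aromatic bromination; the only free position ortho to the phenol (para is blocked by the acetyl group) should be brominated much faster than the ketone α-position.

Step 5
Reactants: 6 1-(3-bromo-4-hydroxy-5-methoxyphenyl)ethanone
Product: 7 1-(3-bromo-4,5-dihydroxyphenyl)ethanone
Conditions: BBr3 (3 equiv), CH2Cl2, −78 °C to rt; then H2O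
Reagents that add atoms: none
Why: Lewis-acid cleavage of an aryl methyl ether (BBr3 demethylation); the aryl bromide and the ketone are inert to it.

Step 6
Reactants: 7 1-(3-bromo-4,5-dihydroxyphenyl)ethanone
Product: 8 1-[3,4-bis(benzyloxy)-5-bromophenyl]ethanone
Conditions: BnBr (2.4 equiv), K2CO3, DMF, 60 °C
Reagents that add atoms: benzyl bromide, BrCc1ccccc1
Why: Williamson ether synthesis on both catechol oxygens; K2CO3 is too weak to C-alkylate the methyl ketone.

Step 7
Reactants: 8 1-[3,4-bis(benzyloxy)-5-bromophenyl]ethanone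
Product: 9 1-[3,4-bis(benzyloxy)-5-(4,4,5,5-tetramethyl-1,3,2-dioxaborolan-2-yl)phenyl]ethanone
Conditions: B2pin2 (1.2 equiv), PdCl2(dppf) (3 mol %), KOAc (3 equiv), 1,4-dioxane, 90 °C
Reagents that add atoms: bis(pinacolato)diboron, CC1(C)OB(OC1(C)C)B1OC(C)(C)C(C)(C)O1
Why: Miyaura borylation of an aryl bromide; the ketone is tolerated, and boron is placed on the less hindered partner, which has only one ortho oxygen and should resist protodeboronation.

Step 8
Reactants: 4 6-iodo-5,7,4'-tri-O-benzylapigenin; 9 1-[3,4-bis(benzyloxy)-5-(4,4,5,5-tetramethyl-1,3,2-dioxaborolan-2-yl)phenyl]ethanone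
Product: 10 biaryl ketone, 6-[5-acetyl-2,3-bis(benzyloxy)phenyl]-5,7-bis(benzyloxy)-2-(4-benzyloxyphenyl)-4H-chromen-4-one
Conditions: Pd(OAc)2 (5 mol %), SPhos (10 mol %), K3PO4 (3 equiv), toluene/H2O 10:1, 90 °C
Reagents that add atoms: none
Why: Suzuki–Miyaura coupling; the bulky electron-rich biarylphosphine is suited to the tri-ortho-substituted biaryl, and the bond is made before any stereocentre exists.

Step 9
Reactants: 10 biaryl ketone
Product: 11 biaryl vinyl bromide, 6-[2,3-bis(benzyloxy)-5-(1-bromovinyl)phenyl]-5,7-bis(benzyloxy)-2-(4-benzyloxyphenyl)-4H-chromen-4-one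
Conditions: P(OPh)3 (1.2 equiv), Br2 (1.2 equiv), CH2Cl2, −60 °C; then Et3N (1.3 equiv) and 10, −60 °C to rt; filtration through basic alumina, used at once
Reagents that add atoms: bromine, BrBr (delivered as triphenyl phosphite dibromide formed in the flask)
Why: Conversion of a methyl ketone into a vinyl bromide with a halophosphonium reagent (O-phosphorylation, bromide addition, amine-promoted elimination, driven by the P=O bond); the acetyl group is the only enolisable carbonyl and the flavone carbonyl is a much less reactive vinylogous ester.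

Step 10
Reactants: 12 2,4,6-trihydroxybenzaldehyde
Product: 13 2,4-bis(benzyloxy)-6-hydroxybenzaldehyde
Conditions: BnBr (2.1 equiv), K2CO3 (2.2 equiv), DMF, 0 °C to rt
Reagents that add atoms: benzyl bromide, BrCc1ccccc1
Why: Williamson ether synthesis; after the para and one ortho oxygen are alkylated, the last phenol is locked in a hydrogen bond to the formyl group and should remain free.

Step 11
Reactants: 11 biaryl vinyl bromide; 13 2,4-bis(benzyloxy)-6-hydroxybenzaldehyde (1.5 equiv)
Product: 14 enol ether aldehyde, 2,4-bis(benzyloxy)-6-({1-[3,4-bis(benzyloxy)-5-{5,7-bis(benzyloxy)-2-(4-benzyloxyphenyl)-4-oxo-4H-chromen-6-yl}phenyl]vinyl}oxy)benzaldehyde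
Conditions: CuI (10 mol %), N,N-dimethylglycine hydrochloride (30 mol %), Cs2CO3 (2 equiv), 1,4-dioxane, 80 °C
Reagents that add atoms: none
Why: Ullmann-type copper-catalysed C–O coupling of a vinyl bromide with a phenol, run with the cheap phenol in excess; the aldehyde has no α-hydrogen and tolerates Cs2CO3.

Step 12
Reactants: 14 enol ether aldehyde
Product: 15 hepta-O-benzyl flavanone–flavone, (2S)-5,7-bis(benzyloxy)-2-[3,4-bis(benzyloxy)-5-{5,7-bis(benzyloxy)-2-(4-benzyloxyphenyl)-4-oxo-4H-chromen-6-yl}phenyl]chroman-4-one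
Conditions: [Rh(cod)Cl]2 (2.5 mol %), DTBM-SEGPHOS (5.5 mol %, the antipode that gives the (2S) product), NaB[3,5-(CF3)2C6H3]4 (5 mol %), degassed 1,4-dioxane, 60 °C
Reagents that add atoms: none
Why: Proposed new method: oxidative addition of the formyl C–H bond (future C4) of 14 to the cationic monovalent rhodium diphosphine complex should give an acyl hydride of trivalent rhodium, whose hydride adds to the internal carbon C2 of the 1,1-disubstituted enol ether while rhodium binds the terminal C3, and C–C reductive elimination from the seven-membered acyl alkyl rhodacycle then forms the C3–C4 bond and frees the catalyst. The closest known reaction type is the rhodium-catalysed, enantioselective, endo-selective intramolecular alkene hydroacylation of ortho-allylbenzaldehydes bearing a 1,1-disubstituted alkene, which gives 3-substituted 3,4-dihydronaphthalen-1(2H)-ones; here the tether CH2 is replaced by the ether oxygen O1 and the alkene is an aryl enol ether, a substrate class on which the reaction has not been shown. The six-membered ring C closes in a formal 6-endo-trig mode, with both alkene carbons ending inside the ring. The single stereocentre C2 is set under catalyst control, the chiral diphosphine selecting one enantiotopic face of the C2=C3 bond in the hydride transfer, and the substrate has no other stereocentre to interfere. The step needs endo over exo regioselectivity (exo would give a 2-aryl-2-methylbenzofuran-3-one) and hydroacylation over decarbonylation: the aryl and oxygen substituents on C2 disfavour the tertiary alkyl rhodium of the exo path, and the chelating diphosphine together with the two ortho oxygens flanking the acyl group should slow CO extrusion. The medium is neutral, so the product cannot racemise by ring opening at C2–O1.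

Step 13
Reactants: 15 hepta-O-benzyl flavanone–flavone
Product: 16 CNP0176432.1, (2S)-2-{3,4-dihydroxy-5-[5,7-dihydroxy-2-(4-hydroxyphenyl)-4-oxo-4H-chromen-6-yl]phenyl}-5,7-dihydroxychroman-4-one
Conditions: H2 (1 atm), 10 % Pd on carbon, THF/MeOH 1:1, rt, stopped at full debenzylation
Reagents that add atoms: none
Why: Catalytic hydrogenolysis of benzyl ethers under neutral conditions, which leaves C2 untouched; the flavone C2=C3 bond, the aryl ketones and the cyclic benzylic C2–O1 bond should react much more slowly than the seven O-benzyl groups.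

**Compound list**

1 | apigenin | O=c1cc(-c2ccc(O)cc2)oc2cc(O)cc(O)c12 | starting material
2 | 7,4'-di-O-benzylapigenin | O=c1cc(-c2ccc(OCc3ccccc3)cc2)oc2cc(OCc3ccccc3)cc(O)c12 | intermediate
3 | 6-iodo-7,4'-di-O-benzylapigenin | O=c1cc(-c2ccc(OCc3ccccc3)cc2)oc2cc(OCc3ccccc3)c(I)c(O)c12 | intermediate
4 | 6-iodo-5,7,4'-tri-O-benzylapigenin | O=c1cc(-c2ccc(OCc3ccccc3)cc2)oc2cc(OCc3ccccc3)c(I)c(OCc3ccccc3)c12 | intermediate
5 | acetovanillone | CC(=O)c1ccc(O)c(OC)c1 | starting material
6 | 1-(3-bromo-4-hydroxy-5-methoxyphenyl)ethanone | CC(=O)c1cc(OC)c(O)c(Br)c1 | intermediate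
7 | 1-(3-bromo-4,5-dihydroxyphenyl)ethanone | CC(=O)c1cc(O)c(O)c(Br)c1 | intermediate
8 | 1-[3,4-bis(benzyloxy)-5-bromophenyl]ethanone | CC(=O)c1cc(OCc2ccccc2)c(OCc2ccccc2)c(Br)c1 | intermediate
9 | 1-[3,4-bis(benzyloxy)-5-(4,4,5,5-tetramethyl-1,3,2-dioxaborolan-2-yl)phenyl]ethanone | CC(=O)c1cc(OCc2ccccc2)c(OCc2ccccc2)c(B2OC(C)(C)C(C)(C)O2)c1 | intermediate
10 | biaryl ketone, 6-[5-acetyl-2,3-bis(benzyloxy)phenyl]-5,7-bis(benzyloxy)-2-(4-benzyloxyphenyl)-4H-chromen-4-one | CC(=O)c1cc(OCc2ccccc2)c(OCc2ccccc2)c(-c2c(OCc3ccccc3)cc3oc(-c4ccc(OCc5ccccc5)cc4)cc(=O)c3c2OCc2ccccc2)c1 | intermediate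
11 | biaryl vinyl bromide, 6-[2,3-bis(benzyloxy)-5-(1-bromovinyl)phenyl]-5,7-bis(benzyloxy)-2-(4-benzyloxyphenyl)-4H-chromen-4-one | C=C(Br)c1cc(OCc2ccccc2)c(OCc2ccccc2)c(-c2c(OCc3ccccc3)cc3oc(-c4ccc(OCc5ccccc5)cc4)cc(=O)c3c2OCc2ccccc2)c1 | intermediate
12 | 2,4,6-trihydroxybenzaldehyde | O=Cc1c(O)cc(O)cc1O | starting material
13 | 2,4-bis(benzyloxy)-6-hydroxybenzaldehyde | O=Cc1c(O)cc(OCc2ccccc2)cc1OCc1ccccc1 | intermediate
14 | enol ether aldehyde | O=Cc1c(OC(=C)c2cc(OCc3ccccc3)c(OCc3ccccc3)c(-c3c(OCc4ccccc4)cc4oc(-c5ccc(OCc6ccccc6)cc5)cc(=O)c4c3OCc3ccccc3)c2)cc(OCc2ccccc2)cc1OCc1ccccc1 | intermediate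
15 | hepta-O-benzyl (2S)-flavanone–flavone | O=C1C[C@@H](c2cc(OCc3ccccc3)c(OCc3ccccc3)c(-c3c(OCc4ccccc4)cc4oc(-c5ccc(OCc6ccccc6)cc5)cc(=O)c4c3OCc3ccccc3)c2)Oc2cc(OCc3ccccc3)cc(OCc3ccccc3)c21 | intermediate
16 | CNP0176432.1 | O=C1C[C@@H](c2cc(O)c(O)c(-c3c(O)cc4oc(-c5ccc(O)cc5)cc(=O)c4c3O)c2)Oc2cc(O)cc(O)c21 | target

**Count and risks**

Total step count: 13. Longest linear sequence: 9 steps (steps 4, 5, 6, 7, 8, 9, 11, 12, 13).

Steps most likely to fail:

1. Step 12 (bears the label). The acyl rhodium hydride may lose CO instead of inserting the alkene. The hydride may add with exo regiochemistry. Facial discrimination of the enol ether may be poor, or the many ether oxygens may bind and slow the catalyst. Fallback by known chemistry, with the stereocentre set before ring closure and the same C3–C4 bond formed by carbene umpolung, setting out from 10 and 13 and returning at 15: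
   - Ketone 10 would be brominated at the methyl group with phenyltrimethylammonium tribromide (THF, 0 °C) to the 2-bromo ketone F1.
   - Corey–Bakshi–Shibata reduction with (S)-2-methyl-CBS-oxazaborolidine and BH3·SMe2 (THF, −20 °C) should give the (S)-bromohydrin F2.
   - Mitsunobu etherification of F2 with phenol 13 (PPh3, DIAD, toluene, −20 °C) should proceed with inversion to the (R)-aryl ether F3.
   - An N-heterocyclic carbene generated from 3-benzyl-5-(2-hydroxyethyl)-4-methylthiazolium chloride (20 mol %) and DBU (1.1 equiv, toluene, 60 °C) should add to the aldehyde, and the resulting acyl anion equivalent should displace the primary bromide intramolecularly to give 15.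
   - The base makes this closure less safe for the C2 configuration than the neutral key step, so it would be stopped at full conversion.

2. Step 11. The vinyl bromide may lose HBr to the aryl alkyne under hot carbonate, and the chelated, ortho-formyl phenol may couple slowly. Fallback with reversed polarity and an oxidative coupling at room temperature, setting out from 11 and returning at 14:
   - Borylation of 11 (B2pin2, PdCl2(PPh3)2, PPh3, KOPh, toluene, 50 °C) should give the 1-arylvinyl boronate F4.
   - Chan–Lam coupling of F4 with phenol 13 (Cu(OAc)2 20 mol %, pyridine, 4 Å molecular sieves, O2 1 atm, CH2Cl2, rt) should give 14.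

3. Step 9. The electron-rich 1-bromovinyl arene may ionise or add HBr during formation and isolation and revert to the ketone. Fallback through a more robust enol derivative and a palladium-catalysed C–O coupling, which bypasses the bromide and the copper step, setting out from 10 and returning at 14:
   - Ketone 10 would be converted into the enol triflate F5 with KN(SiMe3)2 and N-phenylbis(trifluoromethanesulfonimide) (THF, −78 °C).
   - Coupling of F5 with phenol 13 (Pd2(dba)3, 2-(di-tert-butylphosphino)biphenyl, K3PO4, toluene, 80 °C) should give 14.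

**Further compounds**

F1 | step 12 | 2-bromo ketone, 6-[2,3-bis(benzyloxy)-5-(bromoacetyl)phenyl]-5,7-bis(benzyloxy)-2-(4-benzyloxyphenyl)-4H-chromen-4-one | BrCC(=O)c1cc(OCc2ccccc2)c(OCc2ccccc2)c(-c2c(OCc3ccccc3)cc3oc(-c4ccc(OCc5ccccc5)cc4)cc(=O)c3c2OCc2ccccc2)c1
F2 | step 12 | (S)-bromohydrin, 6-{2,3-bis(benzyloxy)-5-[(1S)-2-bromo-1-hydroxyethyl]phenyl}-5,7-bis(benzyloxy)-2-(4-benzyloxyphenyl)-4H-chromen-4-one | O[C@H](CBr)c1cc(OCc2ccccc2)c(OCc2ccccc2)c(-c2c(OCc3ccccc3)cc3oc(-c4ccc(OCc5ccccc5)cc4)cc(=O)c3c2OCc2ccccc2)c1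
F3 | step 12 | (R)-aryl ether, 2,4-bis(benzyloxy)-6-{(1R)-1-[3,4-bis(benzyloxy)-5-{5,7-bis(benzyloxy)-2-(4-benzyloxyphenyl)-4-oxo-4H-chromen-6-yl}phenyl]-2-bromoethoxy}benzaldehyde | O=Cc1c(O[C@@H](CBr)c2cc(OCc3ccccc3)c(OCc3ccccc3)c(-c3c(OCc4ccccc4)cc4oc(-c5ccc(OCc6ccccc6)cc5)cc(=O)c4c3OCc3ccccc3)c2)cc(OCc2ccccc2)cc1OCc1ccccc1
F4 | step 11 | 1-arylvinyl boronate, 6-{2,3-bis(benzyloxy)-5-[1-(4,4,5,5-tetramethyl-1,3,2-dioxaborolan-2-yl)vinyl]phenyl}-5,7-bis(benzyloxy)-2-(4-benzyloxyphenyl)-4H-chromen-4-one | C=C(B1OC(C)(C)C(C)(C)O1)c1cc(OCc2ccccc2)c(OCc2ccccc2)c(-c2c(OCc3ccccc3)cc3oc(-c4ccc(OCc5ccccc5)cc4)cc(=O)c3c2OCc2ccccc2)c1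
F5 | step 9 | enol triflate, 1-[3,4-bis(benzyloxy)-5-{5,7-bis(benzyloxy)-2-(4-benzyloxyphenyl)-4-oxo-4H-chromen-6-yl}phenyl]vinyl trifluoromethanesulfonate | C=C(OS(=O)(=O)C(F)(F)F)c1cc(OCc2ccccc2)c(OCc2ccccc2)c(-c2c(OCc3ccccc3)cc3oc(-c4ccc(OCc5ccccc5)cc4)cc(=O)c3c2OCc2ccccc2)c1
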